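Readings and results were generated by integration with constants of no real substance; scatter was added.

I decided to treat the fall of the starting complex as second-order, the way step growth is followed by plotting the reciprocal of what is left against time.

| flask | starting complex | incoming ligand | leaving ligand | scavenger | remark | time |
|---|---|---|---|---|---|---|
| spring | 10 mM | 0.70 equiv | 0.50 equiv | 0.15 equiv | run made earlier |  |
| midnight | 10 mM | 0.70 equiv | 0.50 equiv | 0.60 equiv | run made earlier |  |
| noon | 15 mM | 0.70 equiv | 0.50 equiv | 0.30 equiv | run made earlier |  |
| flask | 10 mM | 0.700 equiv | 0.500 equiv | 0.300 equiv |  | 2.5 h |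

| run | time / h | starting complex / % | complex with one exchanged / % |
|---|---|---|---|
| spring | 0.667 | 3 | 16 |
| spring | 1.33 | 0 | 12 |
| spring | 2.00 | 2 | 12 |
| spring | 2.50 | 1 | 9 |
| midnight | 0.200 | 9 | 20 |
| midnight | 0.500 | 4 | 19 |
| midnight | 1.00 | 0 | 19 |
| midnight | 2.50 | 2 | 14 |
| noon | 0.667 | 2 | 17 |
| noon | 1.33 | 1 | 10 |
| noon | 2.00 | 1 | 9 |
| noon | 2.50 | 1 | 9 |

(scatter of a reading: 1.5 percentage points)

1. part of the starting complex that has reacted at 2.5 h
2. share of the unused incoming ligand that is free and not bound as idle adduct, at 2.5 h

- the earlier runs do not show how much of incoming ligand is bound; that part of a forecast is a guess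
- a reading or a percentage of leaving ligand counts all its forms, free or not

Could the fall be first-order? In the midnight run 9% stood at 0.200 h; a first-order fall through that reading gives 0.243% at 0.500 h, but the reading is 4%, so I dropped it.

That first midnight reading gave 0.0198 h for τ, my clock time: the reading time multiplied by the share left and divided by the share gone, which is the first half-life of a second-order fall. The share left at time t is then τ/(τ + t).

Do scavenger and concentration move τ? The spring run, with 0.15 equiv of scavenger against 0.60 equiv, reads 0.0206 h, about the same. The noon run, scaled by its [starting complex], reads 0.0204 h, though its 2% carries a scatter of 1.5 percentage points. So I took τ as inversely proportional to [starting complex] at held equivalents.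

For the flask I reckoned 0.785% left at 2.5 h, so I expected 99.2% to have reacted. The runs show no bound incoming ligand, so I reckoned nothing for the free share.

The forecast gave 99% reacted (97% to 100%) and 60% of the unused incoming ligand free (20% to 95%), saying "the free share is a guess".

The flask gave 99.3% reacted and 44.5% of the unused incoming ligand free.

    starting complex + incoming ligand → leaving ligand + complex with one exchanged (k = 18.9 M⁻¹ min⁻¹)
    complex with one exchanged + incoming ligand → leaving ligand + complex with two exchanged (k = 9.35 M⁻¹ min⁻¹)
    complex with two exchanged + incoming ligand → leaving ligand + complex with three exchanged (k = 59.4 M⁻¹ min⁻¹)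
    complex with three exchanged + incoming ligand → leaving ligand + complex with four exchanged (k = 9.73 M⁻¹ min⁻¹)
    leaving ligand + incoming ligand ⇌ idle adduct, settled at all times (K = 150 M⁻¹)
    scavenger + leaving ligand → scavenged by-product (k = 341 M⁻¹ min⁻¹)
    leaving ligand + complex with one exchanged → side product (k = 0.196 M⁻¹ min⁻¹)
    2 starting complex → homo dimer (k = 21.7 M⁻¹ min⁻¹)

Just after the start of the flask, the loss of two starting complex to homo dimer used starting complex 4.7 times as fast as the exchange to complex with one exchanged. At 1.25 h, τ gives 1.56% left in the flask, which held 1.38%.

In a neighbour flask charged with 40 mM of starting complex, at the same equivalents, τ shrinks to 0.00495 h, which gives 99.8% reacted at 2.5 h; the computed result is 99.8%.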